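The α-methylene lactone is traced back to an α-phosphono lactone, and its C7–C11 bond to an intramolecular SN2 opening of a C6–C7 epoxide by a phosphonoacetate carbanion hung on the C8 oxygen. This exploits the contiguous C6(O)–C7(C11)–C8(O) triad of ring B (cyclohexene C5–C10), in which C11 is cis to O8 and trans to O6: one operation closes the cis-fused γ-lactone, sets C7 and frees the C6 hydroxyl for angeloylation. The precursor is an epoxy enoate carrying the C8 phosphonoacetate anti to the oxirane, a C10 allyl ester and the silylated C4 side chain; it is reached from a furan Diels–Alder adduct by exo-epoxidation, oxa-bridge opening and Mitsunobu inversion.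

Key step: step 8

Remarks
- Atom labels: ring B = C5–C10 with C5=C10; C6 carries the angelate; C7/C8 are the lactone fusion (oxygen on C8); C9 is CH2; C14 is the carbinol carbon on C10; the chain on C5 is C4(H)(CH3)–C3–C2–C1–OH; the lactone carbons are C11 (bearing C13H2) and C12 (C=O).
- Assumption: boronic ester 3 is made in one step rather than bought, and compounds 18 and 21–24 are carried as C11 epimer mixtures (the SMILES show one epimer), which converge in step 12.
- Endo and exo Diels–Alder adducts formed on the same acrylate face have opposite bridgeheads, so only the endo isomer 13 is carried on.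
- The oxirane is placed on the bicyclic alkene, where only the exo face is open; its anti relationship to the C8 ester then comes from an inversion, not from a face-selective epoxidation.
- The antipode of the step 4 catalyst is to be confirmed by MTPA-ester analysis of 15; the other antipode is made from (S)-α,α-diphenylprolinol.

Step 1
Reactants: 1 allyl tert-butyldimethylsilyl ether; 2 pinacolborane
Product: 3 3-(tert-butyldimethylsilyloxy)propylboronic acid pinacol ester
Conditions: [Ir(cod)Cl]2 (1.5 mol%), dppm (3 mol%), CH2Cl2, rt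
Reagents that add atoms: none
Why: Iridium-catalysed anti-Markovnikov hydroboration of a terminal alkene with pinacolborane puts boron on the terminal carbon and leaves the silyl ether alone.

Step 2
Reactants: 4 ethyl N,N-diisopropylcarbamate; 3 3-(tert-butyldimethylsilyloxy)propylboronic acid pinacol ester
Product: 7 (R)-5-(tert-butyldimethylsilyloxy)pentan-2-ylboronic acid pinacol ester, via lithiated carbamate 5 (not isolated), via boronate complex 6 (not isolated)
Conditions: s-BuLi, (−)-sparteine, Et2O, −78 °C; then 3, −78 °C; then MgBr2·OEt2, reflux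
Reagents that add atoms: none
Why: Sparteine-mediated asymmetric deprotonation removes the pro-S hydrogen to give the configurationally stable (S)-lithio carbamate, which is borylated with retention and rearranges by a stereospecific 1,2-metallate shift with inversion (lithiation–borylation homologation), so the diamine sets C4 as (R).

Step 3
Reactants: 8 furan; 7 (R)-5-(tert-butyldimethylsilyloxy)pentan-2-ylboronic acid pinacol ester
Product: 11 (R)-2-[5-(tert-butyldimethylsilyloxy)pentan-2-yl]furan, via 2-furyllithium 9 (not isolated), via furyl boronate complex 10 (not isolated)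
Conditions: 8, n-BuLi, THF, −78 °C → rt; then 7, −78 °C; then NBS, THF, −78 °C → rt
Reagents that add atoms: none
Why: Bromination of the furyl ring of the boronate complex triggers a 1,2-migration of the secondary alkyl group with retention, followed by loss of boron and bromide (stereospecific metal-free sp2–sp3 coupling of a boronate complex), so C4 stays (R).

Step 4
Reactants: 11 (R)-2-[5-(tert-butyldimethylsilyloxy)pentan-2-yl]furan; 12 allyl acrylate
Product: 13 allyl (1S,2S,4S)-1-[(2R)-5-(tert-butyldimethylsilyloxy)pentan-2-yl]-7-oxabicyclo[2.2.1]hept-5-ene-2-carboxylate (endo ester)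
Conditions: protonated oxazaborolidine catalyst [(R)-α,α-diphenylprolinol + tri-o-tolylboroxine; HNTf2] (20 mol%), CH2Cl2, −78 → −40 °C; chromatographic removal of the exo isomer
Reagents that add atoms: none
Why: In this Lewis-acid-catalysed enantioselective Diels–Alder reaction the 2-alkyl group of the furan directs the ester carbon next to the substituted bridgehead, low temperature favours the kinetic endo adduct, and the chiral boron cation shields one acrylate face, so the (1S,4S) bridgeheads are set by the catalyst and not by the remote C4 centre.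

Step 5
Reactants: 13 endo Diels–Alder adduct
Product: 14 exo-5,6-epoxide of 13
Conditions: m-CPBA, NaHCO3, CH2Cl2, 0 °C → rt
Reagents that add atoms: m-CPBA, O=C(OO)c1cccc(Cl)c1
Why: Peracid (Prilezhaev) epoxidation of the strained 7-oxanorbornene alkene can only occur on the exo face, syn to the oxygen bridge, and is much faster than attack on the electron-poor allyl ester alkene, so the future C6 and C7 oxygens are fixed cis to the future C8 oxygen and retro-cycloaddition is shut off.

Step 6
Reactants: 14 exo-epoxide of the adduct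
Product: 15 allyl (1R,5S,6S)-2-[(2R)-5-(tert-butyldimethylsilyloxy)pentan-2-yl]-5-hydroxy-7-oxabicyclo[4.1.0]hept-2-ene-3-carboxylate (C8–OH and oxirane on the same face)
Conditions: LiN(SiMe3)2 (1.1 equiv), THF, −78 °C; aq. NH4Cl
Reagents that add atoms: none
Why: Deprotonation α to the ester and E1cB β-elimination of the bridging oxygen (base-induced oxa-bridge opening of a 7-oxanorbornane-2-carboxylate) is driven by strain release, creates the C5=C10 enoate and frees the C8 hydroxyl without touching a stereocentre, while one equivalent of base at low temperature avoids γ-deprotonation at C4.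

Step 7
Reactants: 15 cis-epoxy alcohol; 16 diethylphosphonoacetic acid
Product: 17 allyl (1R,5R,6S)-5-{[2-(diethoxyphosphoryl)acetyl]oxy}-2-[(2R)-5-(tert-butyldimethylsilyloxy)pentan-2-yl]-7-oxabicyclo[4.1.0]hept-2-ene-3-carboxylate (C8 ester anti to the oxirane)
Conditions: 16, PPh3, DIAD, THF, 0 °C → rt
Reagents that add atoms: none
Why: Mitsunobu esterification with the acidic phosphonoacetic acid displaces the C8 oxyphosphonium by SN2 with clean inversion, turning the cis-epoxy alcohol into the anti epoxy ester needed for backside attack at C7.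

Step 8
Reactants: 17 anti epoxy phosphonoacetate
Product: 18 allyl (3ξ,3aS,4S,7aR)-3-(diethoxyphosphoryl)-4-hydroxy-5-[(2R)-5-(tert-butyldimethylsilyloxy)pentan-2-yl]-2-oxo-2,3,3a,4,7,7a-hexahydro-1-benzofuran-6-carboxylate (α-phosphono cis-lactone with free C6–OH)
Conditions: LiCl, DBU, MeCN, rt (40 °C if slow); aq. NH4Cl
Reagents that add atoms: none
Why: LiCl and DBU generate the lithium-chelated phosphonoacetate carbanion, whose carbon attacks C7 from the face of the C8 ester oxygen and opposite to the oxirane oxygen (intramolecular SN2 epoxide opening, the ester-tethered version of stabilised-carbanion epoxide alkylations that lead to γ-lactones). The lactone ring C11–C12–O–C8–C7 closes in the 5-exo-tet mode and is therefore cis-fused to ring B. The new stereocentre C7 is set by inversion at the epoxide carbon, so it follows from the exo epoxide of step 5 and the inverted C8 ester of step 7; C6 keeps its oxygen on the opposite face, and C11 is epimerisable and disappears in step 12. The step needs attack at C7 and not at C6: the three-atom tether reaches C7 in a trans-diaxial 5-exo geometry, whereas C6 would need a bridged 6-endo transition state. The C10 ester keeps the C5=C10 alkene electron-poor, so neither SN2′ attack at C10 nor ionisation at allylic C6 should compete. The liberated C6 alkoxide is quenched by the acidic phosphono lactone, whose enolate form protects the lactone carbonyl from translactonisation until work-up.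

Step 9
Reactants: 18 α-phosphono cis-lactone alcohol; 19 angelic acid
Product: 21 C6 angelate of the phosphono lactone, via angelic 2,4,6-trichlorobenzoic anhydride 20 (not isolated)
Conditions: 19, 2,4,6-Cl3C6H2COCl, Et3N, toluene, rt; then 18, 75 °C
Reagents that add atoms: none
Why: Mixed-anhydride (Yamaguchi-type) esterification delivers the angeloyl group from the preformed anhydride to the secondary C6 alcohol at its less hindered carbonyl, and leaving out nucleophilic catalysts avoids Z-to-E isomerisation to the tiglate.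

Step 10
Reactants: 21 C6 angelate allyl ester
Product: 22 C10 carboxylic acid
Conditions: Pd(PPh3)4 (5 mol%), morpholine, THF, rt; aq. citric acid
Reagents that add atoms: none
Why: Palladium-catalysed allyl transfer to morpholine (Tsuji–Trost deallylation) cleaves only the allyl ester and leaves the lactone, angelate, phosphonate and silyl ether untouched.

Step 11
Reactants: 22 C10 carboxylic acid
Product: 24 C14 primary allylic alcohol, via mixed carbonic anhydride 23 (not isolated)
Conditions: i-BuOCOCl, N-methylmorpholine, THF, −15 °C; then NaBH4, H2O, −15 → 0 °C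
Reagents that add atoms: none
Why: Activation as the isobutyl carbonic anhydride lets NaBH4 reduce the acid to the alcohol at low temperature much faster than it attacks the lactone or the angelate (chemoselective mixed-anhydride reduction), and the reduction is placed before the methylene lactone exists, so no conjugate reduction can occur.

Step 12
Reactants: 24 phosphono lactone with C14–OH
Product: 25 α-methylene lactone with C1–OTBS
Conditions: 37% aq. HCHO, K2CO3, THF, 0 °C → rt
Reagents that add atoms: formaldehyde, C=O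
Why: Horner–Wadsworth–Emmons olefination of the α-phosphono lactone with formaldehyde under mild carbonate base gives the exocyclic methylene and removes the C11 stereocentre.

Step 13
Reactants: 25 silyl-protected target
Product: 26 CNP0106570.2
Conditions: HF·pyridine, pyridine, THF, 0 °C → rt
Reagents that add atoms: none
Why: Buffered fluoride cleavage of the primary tert-butyldimethylsilyl ether (desilylation) frees C1–OH under conditions that the α-methylene lactone, the angelate and the allylic alcohol should tolerate.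

Compound list
1 | allyl tert-butyldimethylsilyl ether | C=CCO[Si](C)(C)C(C)(C)C | starting material
2 | pinacolborane | CC1(C)OBOC1(C)C | starting material
3 | tert-butyl(dimethyl)[3-(4,4,5,5-tetramethyl-1,3,2-dioxaborolan-2-yl)propoxy]silane | CC1(C)OB(CCCO[Si](C)(C)C(C)(C)C)OC1(C)C | intermediate
4 | ethyl N,N-diisopropylcarbamate | CCOC(=O)N(C(C)C)C(C)C | starting material
5 | (S)-1-lithioethyl N,N-diisopropylcarbamate (sparteine complex) | C[C@H]([Li])OC(=O)N(C(C)C)C(C)C | intermediate (not isolated)
6 | lithium boronate complex from 5 and 3 (boron in place of lithium, retention) | C[C@@H](OC(=O)N(C(C)C)C(C)C)[B-]1(CCCO[Si](C)(C)C(C)(C)C)OC(C)(C)C(C)(C)O1.[Li+] | intermediate (not isolated)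
7 | tert-butyl(dimethyl){[(4R)-4-(4,4,5,5-tetramethyl-1,3,2-dioxaborolan-2-yl)pentyl]oxy}silane | CC1(C)OB(OC1(C)C)[C@H](C)CCCO[Si](C)(C)C(C)(C)C | intermediate
8 | furan | c1ccoc1 | starting material
9 | 2-furyllithium | [Li]c1ccco1 | intermediate (not isolated)
10 | lithium 2-furyl boronate complex of 7 | C[C@H](CCCO[Si](C)(C)C(C)(C)C)[B-]1(c2ccco2)OC(C)(C)C(C)(C)O1.[Li+] | intermediate (not isolated)
11 | tert-butyl{[(4R)-4-(furan-2-yl)pentyl]oxy}dimethylsilane | C[C@H](CCCO[Si](C)(C)C(C)(C)C)c1ccco1 | intermediate
12 | allyl acrylate | C=CC(=O)OCC=C | starting material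
13 | allyl (1S,2S,4S)-1-[(2R)-5-(tert-butyldimethylsilyloxy)pentan-2-yl]-7-oxabicyclo[2.2.1]hept-5-ene-2-carboxylate (endo ester) | C=CCOC(=O)[C@H]1C[C@H]2C=C[C@]1([C@H](C)CCCO[Si](C)(C)C(C)(C)C)O2 | intermediate
14 | exo-5,6-epoxide of 13 (oxirane syn to the oxygen bridge) | C=CCOC(=O)[C@H]1C[C@H]2[C@@H]3O[C@@H]3[C@]1([C@H](C)CCCO[Si](C)(C)C(C)(C)C)O2 | intermediate
15 | allyl (1R,5S,6S)-2-[(2R)-5-(tert-butyldimethylsilyloxy)pentan-2-yl]-5-hydroxy-7-oxabicyclo[4.1.0]hept-2-ene-3-carboxylate (6,7-epoxide cis to C8–OH) | O[C@H]1CC(C(=O)OCC=C)=C([C@H](C)CCCO[Si](C)(C)C(C)(C)C)[C@H]2O[C@@H]12 | intermediate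
16 | diethylphosphonoacetic acid | CCOP(=O)(OCC)CC(=O)O | starting material
17 | allyl (1R,5R,6S)-5-{[2-(diethoxyphosphoryl)acetyl]oxy}-2-[(2R)-5-(tert-butyldimethylsilyloxy)pentan-2-yl]-7-oxabicyclo[4.1.0]hept-2-ene-3-carboxylate (6,7-epoxide anti to the C8 ester) | CCOP(=O)(OCC)CC(=O)O[C@@H]1CC(C(=O)OCC=C)=C([C@H](C)CCCO[Si](C)(C)C(C)(C)C)[C@H]2O[C@@H]12 | intermediate
18 | allyl (3ξ,3aS,4S,7aR)-3-(diethoxyphosphoryl)-4-hydroxy-5-[(2R)-5-(tert-butyldimethylsilyloxy)pentan-2-yl]-2-oxo-2,3,3a,4,7,7a-hexahydro-1-benzofuran-6-carboxylate | CCOP(=O)(OCC)[C@@H]1C(=O)O[C@@H]2CC(C(=O)OCC=C)=C([C@H](C)CCCO[Si](C)(C)C(C)(C)C)[C@@H](O)[C@H]12 | intermediate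
19 | angelic acid, (2Z)-2-methylbut-2-enoic acid | C/C=C(/C)C(=O)O | starting material
20 | (2Z)-2-methylbut-2-enoic 2,4,6-trichlorobenzoic anhydride | C/C=C(/C)C(=O)OC(=O)c1c(Cl)cc(Cl)cc1Cl | intermediate (not isolated)
21 | allyl (3ξ,3aR,4S,7aR)-3-(diethoxyphosphoryl)-4-{[(2Z)-2-methylbut-2-enoyl]oxy}-5-[(2R)-5-(tert-butyldimethylsilyloxy)pentan-2-yl]-2-oxo-2,3,3a,4,7,7a-hexahydro-1-benzofuran-6-carboxylate | CCOP(=O)(OCC)[C@@H]1C(=O)O[C@@H]2CC(C(=O)OCC=C)=C([C@H](C)CCCO[Si](C)(C)C(C)(C)C)[C@@H](OC(=O)/C(C)=C\C)[C@H]12 | intermediate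
22 | the 6-carboxylic acid corresponding to 21 (C10–CO2H) | CCOP(=O)(OCC)[C@@H]1C(=O)O[C@@H]2CC(C(=O)O)=C([C@H](C)CCCO[Si](C)(C)C(C)(C)C)[C@@H](OC(=O)/C(C)=C\C)[C@H]12 | intermediate
23 | mixed isobutyl carbonic anhydride of 22 | CCOP(=O)(OCC)[C@@H]1C(=O)O[C@@H]2CC(C(=O)OC(=O)OCC(C)C)=C([C@H](C)CCCO[Si](C)(C)C(C)(C)C)[C@@H](OC(=O)/C(C)=C\C)[C@H]12 | intermediate (not isolated)
24 | (3ξ,3aR,4S,7aR)-3-(diethoxyphosphoryl)-6-(hydroxymethyl)-5-[(2R)-5-(tert-butyldimethylsilyloxy)pentan-2-yl]-2-oxo-2,3,3a,4,7,7a-hexahydro-1-benzofuran-4-yl (2Z)-2-methylbut-2-enoate | CCOP(=O)(OCC)[C@@H]1C(=O)O[C@@H]2CC(CO)=C([C@H](C)CCCO[Si](C)(C)C(C)(C)C)[C@@H](OC(=O)/C(C)=C\C)[C@H]12 | intermediate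
25 | (3aR,4S,7aR)-6-(hydroxymethyl)-3-methylidene-5-[(2R)-5-(tert-butyldimethylsilyloxy)pentan-2-yl]-2-oxo-2,3,3a,4,7,7a-hexahydro-1-benzofuran-4-yl (2Z)-2-methylbut-2-enoate | C=C1C(=O)O[C@@H]2CC(CO)=C([C@H](C)CCCO[Si](C)(C)C(C)(C)C)[C@@H](OC(=O)/C(C)=C\C)[C@H]12 | intermediate
26 | CNP0106570.2, (3aR,4S,7aR)-6-(hydroxymethyl)-5-[(2R)-5-hydroxypentan-2-yl]-3-methylidene-2-oxo-2,3,3a,4,7,7a-hexahydro-1-benzofuran-4-yl (2Z)-2-methylbut-2-enoate | C=C1C(=O)O[C@@H]2CC(CO)=C([C@H](C)CCCO)[C@@H](OC(=O)/C(C)=C\C)[C@H]12 | target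

Total step count: 13. Longest linear sequence: 13 steps (1 → 3 → 7 → 11 → 13 → 14 → 15 → 17 → 18 → 21 → 22 → 24 → 25 → 26).

Steps most likely to fail

Step 8. The ester tether must rotate into the s-cis arrangement, and a stabilised phosphonate carbanion is a slow epoxide opener. While it waits, base may degrade the epoxy enoate by elimination and aromatisation, or the carbanion may attack allylic C6. The fallback sets out from 15 and comes back at 25; it replaces the tether nucleophile by a malonate, the classical carbon partner of epoxides, and makes the methylene by decarboxylative Mannich methylenation. Mitsunobu esterification of 15 with mono-tert-butyl malonate (PPh3, DIAD, THF) gives the anti epoxy tert-butyl malonate F1. Cs2CO3 in DMF at rt closes the ring to the α-(tert-butoxycarbonyl) cis-lactone alcohol F2. Angeloylation as in step 9 gives the angelate F3, deallylation as in step 10 the C10 acid F4, and mixed-anhydride reduction as in step 11 the C14 alcohol F5. TMSOTf and 2,6-lutidine (CH2Cl2, 0 °C), followed by aqueous citric acid, cleave the tert-butyl ester to the α-carboxy lactone F6. Aqueous formaldehyde with diethylamine (AcOH, NaOAc, rt) then gives 25.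

Step 4. The cycloaddition is reversible, the Lewis acid may instead promote conjugate alkylation of the electron-rich furan, and endo or facial selectivity may erode with the unactivated allyl ester. The fallback sets out from 11 and comes back at 13; it uses a two-point-binding dienophile. Cycloaddition of 11 with 3-acryloyl-1,3-oxazolidin-2-one is catalysed by [Cu((S,S)-t-Bu-box)](SbF6)2 in CH2Cl2 at −78 °C, the ligand antipode that gives this bridgehead sense with furan itself. It gives the endo imide adduct F7, which bromomagnesium allyloxide (allyl alcohol, MeMgBr, THF, 0 °C) converts into 13.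

Step 7. The activated C8 oxyphosphonium may undergo E2 elimination toward C9, followed by aromatisation, or the substitution next to the oxirane may be too slow. The fallback sets out from 11 and comes back at 17; it creates the anti relationship by face-selective epoxidation instead of inversion. Diels–Alder reaction of 11 with 12 under the antipodal catalyst of step 4 gives the (1R,2R,4R) endo adduct F8. LiN(SiMe3)2 (THF, −78 °C) opens the bridge to the (8R)-dienol F9. Carbodiimide esterification with 16 (EDC·HCl, DMAP, CH2Cl2) gives the dienyl phosphonoacetate F10. m-CPBA (NaHCO3, CH2Cl2, 0 °C) should then epoxidise the C6=C7 alkene, the more electron-rich of the two, mainly anti to the C8 ester to give 17, with the syn isomer removed by chromatography.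

Further compounds
F1 | step 8 | allyl (1R,5R,6S)-5-[(3-tert-butoxy-3-oxopropanoyl)oxy]-2-[(2R)-5-(tert-butyldimethylsilyloxy)pentan-2-yl]-7-oxabicyclo[4.1.0]hept-2-ene-3-carboxylate | CC(C)(C)OC(=O)CC(=O)O[C@@H]1CC(C(=O)OCC=C)=C([C@H](C)CCCO[Si](C)(C)C(C)(C)C)[C@H]2O[C@@H]12
F2 | step 8 | α-(tert-butoxycarbonyl) cis-lactone with free C6–OH and C10 allyl ester (C11 unassigned) | CC(C)(C)OC(=O)C1C(=O)O[C@@H]2CC(C(=O)OCC=C)=C([C@H](C)CCCO[Si](C)(C)C(C)(C)C)[C@@H](O)[C@H]12
F3 | step 8 | C6 angelate of F2 | CC(C)(C)OC(=O)C1C(=O)O[C@@H]2CC(C(=O)OCC=C)=C([C@H](C)CCCO[Si](C)(C)C(C)(C)C)[C@@H](OC(=O)/C(C)=C\C)[C@H]12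
F4 | step 8 | C10 carboxylic acid from F3 | CC(C)(C)OC(=O)C1C(=O)O[C@@H]2CC(C(=O)O)=C([C@H](C)CCCO[Si](C)(C)C(C)(C)C)[C@@H](OC(=O)/C(C)=C\C)[C@H]12
F5 | step 8 | C14 alcohol from F4 | CC(C)(C)OC(=O)C1C(=O)O[C@@H]2CC(CO)=C([C@H](C)CCCO[Si](C)(C)C(C)(C)C)[C@@H](OC(=O)/C(C)=C\C)[C@H]12
F6 | step 8 | α-carboxy cis-lactone with C14–OH, C6 angelate and C1–OTBS | OC(=O)C1C(=O)O[C@@H]2CC(CO)=C([C@H](C)CCCO[Si](C)(C)C(C)(C)C)[C@@H](OC(=O)/C(C)=C\C)[C@H]12
F7 | step 4 | 3-{(1S,2S,4S)-1-[(2R)-5-(tert-butyldimethylsilyloxy)pentan-2-yl]-7-oxabicyclo[2.2.1]hept-5-ene-2-carbonyl}-1,3-oxazolidin-2-one (endo) | O=C1OCCN1C(=O)[C@H]1C[C@H]2C=C[C@]1([C@H](C)CCCO[Si](C)(C)C(C)(C)C)O2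
F8 | step 7 | allyl (1R,2R,4R)-1-[(2R)-5-(tert-butyldimethylsilyloxy)pentan-2-yl]-7-oxabicyclo[2.2.1]hept-5-ene-2-carboxylate (endo) | C=CCOC(=O)[C@@H]1C[C@@H]2C=C[C@@]1([C@H](C)CCCO[Si](C)(C)C(C)(C)C)O2
F9 | step 7 | allyl (5R)-5-hydroxy-2-[(2R)-5-(tert-butyldimethylsilyloxy)pentan-2-yl]cyclohexa-1,3-diene-1-carboxylate | O[C@@H]1CC(C(=O)OCC=C)=C([C@H](C)CCCO[Si](C)(C)C(C)(C)C)C=C1
F10 | step 7 | allyl (5R)-5-{[2-(diethoxyphosphoryl)acetyl]oxy}-2-[(2R)-5-(tert-butyldimethylsilyloxy)pentan-2-yl]cyclohexa-1,3-diene-1-carboxylate | CCOP(=O)(OCC)CC(=O)O[C@@H]1CC(C(=O)OCC=C)=C([C@H](C)CCCO[Si](C)(C)C(C)(C)C)C=C1
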